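## The problem

The target 14 is an achiral bis-coumarin in which two 6-methoxy-7-oxygenated 2H-chromen-2-one rings are joined through one oxygen that runs from C3 of unit 1 (the ring that keeps a free 7-hydroxyl) to C7' of unit 2 (a scopoletin residue). There is no stereocentre, so the difficulties are regiochemical and chemoselective. The C3–O–C7' link is an aryl vinyl ether on the α-carbon of an unsaturated lactone; since C3 of a finished coumarin is neither a good electrophile nor easily oxygenated, the ether oxygen is best introduced while C3 is still sp3. O7 and O7' sit in identical 6-methoxy-7-hydroxy surroundings, yet one must end as the ether and the other as a free phenol, so unit 1 has to carry a protecting group on O7 that comes off at the end without touching two aryl methyl ethers. Both lactones open with hydroxide or alkoxide, and both C3=C4 bonds are conjugate acceptors that can also be hydrogenated, which limits the bases and reductants that can be used once unit 2 is attached. The enabling feature is that C3 of unit 1 carries both the ether oxygen and the lactone carbonyl C2: in the ring-opened form it is the methylene of an aryloxyacetate, acidic enough to be enolised. Its enolate can form C3–C4 by attacking a carbonyl carbon already bonded to C4a, and if that carbon is a salicylate ester the closure is a Claisen condensation that delivers C4 as an enol hydroxyl, to be removed afterwards.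

## Retrosynthesis

**O7–benzyl.** The last bond cut is the O7–CH2Ph bond: 14 comes from its 7-O-benzyl ether 13. A protecting group on O7 is unavoidable because O7 and O7' are chemically alike. Benzyl is preferred to silyl or acyl groups because it is indifferent to the amide base, the triflating agent and the palladium-catalysed formate reduction used earlier. It is preferred to an allyl group, which zerovalent palladium and formate would cleave, so that a phenoxide released during the C4 reduction could add to the C4 triflate. The forward step must cleave one benzyl ether beside two methyl ethers, a vinyl aryl ether and two lactones, which points to BCl3 with a cation scavenger at low temperature.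

**C4–H back to C4–O.** The C4–H bond of 13 is traced to a C4–O bond: 13 from the enol triflate 12, and 12 from the 4-hydroxycoumarin 11. The skeleton is not simplified; these two steps are the price of closing the ring at the ester oxidation level. They are acceptable because O4 of 11 is the only acidic hydroxyl in the molecule, and its triflate is an electron-poor vinyl triflate, the substrate class best suited to formate reduction under zerovalent palladium catalysis.

**C3–C4 (key cut).** Cutting C3–C4 of 11 opens the pyranone of unit 1 and gives the diester 10, in which C3 is the methylene of an aryloxyacetate and C4 is the carbon of a methyl salicylate. The neighbouring cuts are each weaker: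
- A cut at C4–C4a would ask an arene to act as nucleophile, with an open regiochemical question and a second, competing arene in unit 2.
- A cut at O1–C2 would require a stereodefined α-aryloxycinnamate.
- A cut at C3–O would require an Ullmann-type coupling on a 3-halocoumarin.
- The nearest neighbour is the same C3–C4 cut at the aldehyde level, an aldol condensation on salicylaldehyde 2. It avoids the later deoxygenation and is held in reserve.

The ester level is preferred because the closure runs at low temperature with a non-nucleophilic base and is made irreversible by enolate formation of the product. It also gives a vinylogous acid that is easy to separate from neutral by-products. Precursor 10 has one ring fewer and is assembled from two ester bonds. The forward reaction must achieve C-acylation without cleaving the aryl ester or touching the lactone of unit 2.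

**Ester C–O.** The O-acyl bond of 10 is cut to give the salicylate 4 and the aryloxyacetic acid 8, joined through the acid chloride 9. This is the convergent point: each half carries one arene with its full oxygen pattern, and the union is an ordinary phenol acylation. The reverse order (bromoacetylation of 4, then etherification with scopoletin 5) would place a phenoxide beside an activated aryl ester and is less safe.

**O7'–CH2.** Acid 8 is cut at the O7'–CH2 bond to scopoletin 5 and tert-butyl bromoacetate 6, via the tert-butyl ester 7. Unit 2 is thus bought complete, and the only phenol of 5 fixes O7' as the ether oxygen. The tert-butyl ester lets the acid be released with acid, so the lactone never meets hydroxide.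

**Arene of unit 1.** Salicylate 4 is traced through acid 3 and aldehyde 2 to 2,4-dihydroxy-5-methoxybenzaldehyde 1. Compound 1 already holds C4a, the future C4 and all three oxygens of unit 1 in the right places. Only functional-group changes remain: benzylation of O4 (selective because O2 is hydrogen-bonded to the formyl group), oxidation of the aldehyde to the acid, and methyl ester formation.

## Roads not taken

**Alternative 1: benzannulation to build the benzo ring of unit 1.**
- Cut: the benzene ring of unit 1 at C5–C6, C4a–C8a and C8–C8a.
- Forward key step: a Dötz reaction of the carbene complex A2, which is (CO)5Cr=C(OMe)C(OtBu)=CH2, with the terminal alkyne of the enyne ester A3 and one CO ligand. It would give the phenol A1, in which the new C8a hydroxyl lies cis to the ester and is ready to lactonise.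
- Merits: the known regiochemistry of the benzannulation (larger alkyne substituent next to the new phenol, carbene methoxy para to it) places all substituents correctly. No C4 oxygen has to be removed. The phenol A1 is only a lactonisation and a tert-butyl ether cleavage from the target, one step fewer after the key step than in the chosen plan.
- Weak points: the complex A2 is an uncommon 1-alkoxyvinyl carbene complex, to be made from Cr(CO)6 and used in stoichiometric amount. The enyne A3 is an electron-poor, stereodefined α-aryloxy enyne that needs several steps from scopoletin 5, with uncertain alkene geometry. The hydroquinone monoether product is sensitive to the oxidative removal of chromium. All of this constructs a benzene ring that can be bought with its three oxygens in place as 1.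
- Comparison: overall the road is no shorter. The chosen plan offsets its extra end-game step with cheap reagents and ordinary two-electron chemistry throughout.

**Alternative 2: indanone ring expansion for the lactone oxygen of unit 2.**
- Cut: O1'–C8a' of unit 2.
- Forward key step: a Baeyer–Villiger oxidation of the indanone A5, with migration of the aryl carbon, to the dihydrocoumarin A4. A dehydrogenation of C3'–C4' and the debenzylation would follow.
- Merits: the aryl migration is electronically favoured, since the methoxy group is para to the migrating carbon. An indanone tolerates bases that would open a coumarin lactone, so the fragment union could be run under harsher conditions than the chosen plan allows. That is a real advantage.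
- Weak points: the disconnection works on the ring that is available intact in scopoletin 5. The indanone A5 already contains the complete coumarin of unit 1 with its C3 ether, so the actual problem must still be solved by other chemistry before the key step. The peracid must then spare electron-rich arenes and the oxygen-substituted C3=C4 bond of unit 1. The indanone phenol A6, which is 6-hydroxy-5-methoxyindan-1-one, has to replace 5 as the source of unit 2, and A6 is a less obvious purchase than scopoletin. Ring expansion and dehydrogenation of A4 add steps with no counterpart in the chosen plan.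
- Comparison: the chosen plan has to carry the lactone of unit 2 through K2CO3, Et3N and an amide base. It does so by using only non-nucleophilic or weak bases and an acidic work-up.

**Alternative 3: closure of the pyranone of unit 1 at C4–C4a.**
- Cut: C4–C4a of unit 1.
- Forward key step: strong acid converts the aryl β-methoxyacrylate A8 (either alkene geometry), an ester of the phenol A9, into a C4 oxocarbenium ion. This attacks the ester aryl ring para to the benzyloxy group and loses methanol, giving the coumarin A7, which is identical with 13.
- Merits: this is the shortest road. It reaches 13 without any oxidation-level correction and would save about three steps.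
- Weak points:
  - The attacking ring of A8 is an O-acylated, hence weakened, phenol.
  - The scopoletin ring on the α-oxygen can attack the same cation through C8' to close a five-membered ring. This is the classical acid cyclodehydration of α-aryloxy carbonyl compounds to benzofurans.
  - Strong acid also threatens the benzyl ether and invites Fries-type acyl migration of the aryl ester.
- Comparison: the chosen plan pays two extra steps (triflation and reduction). In return, the C4–C4a bond is bought in compound 1, no arene has to act as a nucleophile, and no strong acid is used while the benzyl group is present.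

Key step: step 7

Assumption: the target has no stereocentre, so nothing has to be set; 1, 5 and 6 are taken to be purchasable.

## Route

Step 1
Reactants: 1 2,4-dihydroxy-5-methoxybenzaldehyde
Product: 2 4-(benzyloxy)-2-hydroxy-5-methoxybenzaldehyde
Conditions: BnBr (1.05 equiv), NaHCO3, MeCN, 80 °C
Reagents that add atoms: benzyl bromide, BrCc1ccccc1
Why: Regioselective Williamson etherification; the 4-hydroxyl para to the formyl group is the more acidic and is free, whereas the 2-hydroxyl is held in a hydrogen bond to the carbonyl oxygen, so a weak base should alkylate O4 only, as is usual for 2,4-dihydroxybenzaldehydes.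

Step 2
Reactants: 2 4-(benzyloxy)-2-hydroxy-5-methoxybenzaldehyde
Product: 3 4-(benzyloxy)-2-hydroxy-5-methoxybenzoic acid
Conditions: NaClO2, NaH2PO4, 2-methyl-2-butene (excess), t-BuOH/THF/H2O, 0 °C to rt
Reagents that add atoms: sodium chlorite, [Na+].[O-]Cl=O
Why: Pinnick (Lindgren) oxidation of the aldehyde to the acid; the alkene scavenger removes HOCl before it can chlorinate the electron-rich ring, and the hydrogen-bonded phenol and the benzyl ether should be untouched at the buffered pH.

Step 3
Reactants: 3 4-(benzyloxy)-2-hydroxy-5-methoxybenzoic acid
Product: 4 methyl 4-(benzyloxy)-2-hydroxy-5-methoxybenzoate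
Conditions: MeI, KHCO3, DMF, rt
Reagents that add atoms: iodomethane, CI
Why: SN2 alkylation of the carboxylate; hydrogencarbonate deprotonates only the carboxylic acid, and the salicylate-type phenol stays protonated and hydrogen-bonded, so the methyl ester should form without O-methylation of the phenol.

Step 4
Reactants: 5 scopoletin (7-hydroxy-6-methoxy-2H-chromen-2-one); 6 tert-butyl bromoacetate
Product: 7 tert-butyl [(6-methoxy-2-oxo-2H-chromen-7-yl)oxy]acetate
Conditions: K2CO3, acetone, reflux
Reagents that add atoms: none
Why: Williamson ether synthesis between the only phenol of scopoletin and a reactive α-bromo ester; carbonate in acetone does not open the lactone.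

Step 5
Reactants: 7 tert-butyl [(6-methoxy-2-oxo-2H-chromen-7-yl)oxy]acetate
Product: 8 [(6-methoxy-2-oxo-2H-chromen-7-yl)oxy]acetic acid
Conditions: CF3CO2H/CH2Cl2 (1:3), rt
Reagents that add atoms: none
Why: Acidolysis of the tert-butyl ester with loss of 2-methylpropene frees the acid without the hydroxide that would open the coumarin lactone; the aryl ethers and the lactone are stable to trifluoroacetic acid.

Step 6
Reactants: 8 [(6-methoxy-2-oxo-2H-chromen-7-yl)oxy]acetic acid; 4 methyl 4-(benzyloxy)-2-hydroxy-5-methoxybenzoate
Product: 10 methyl 4-(benzyloxy)-5-methoxy-2-({[(6-methoxy-2-oxo-2H-chromen-7-yl)oxy]acetyl}oxy)benzoate, via aryloxyacetyl chloride 9 (not isolated)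
Conditions: (COCl)2, DMF (cat.), CH2Cl2, 0 °C to rt, evaporate; then 4, Et3N, DMAP (cat.), CH2Cl2, 0 °C to rt
Reagents that add atoms: oxalyl chloride, ClC(=O)C(=O)Cl (supplies the chlorine of 9 only; no atom of it remains in 10)
Why: Acid chloride formation followed by DMAP-catalysed O-acylation of the phenol; the acylpyridinium ion is reactive enough to esterify the hydrogen-bonded salicylate hydroxyl, and neither partner has another nucleophilic site.

Step 7
Reactants: 10 methyl 4-(benzyloxy)-5-methoxy-2-({[(6-methoxy-2-oxo-2H-chromen-7-yl)oxy]acetyl}oxy)benzoate
Product: 11 7-(benzyloxy)-4-hydroxy-6-methoxy-3-[(6-methoxy-2-oxo-2H-chromen-7-yl)oxy]-2H-chromen-2-one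
Conditions: LiN(SiMe3)2 (2.5 equiv), THF, −78 to 0 °C (10 added slowly to the base); then 1 M HCl
Reagents that add atoms: none
Why: LiN(SiMe3)2 removes a proton from the OCH2 group flanked by the aryloxy oxygen and the aryl ester carbonyl, the lithium enolate adds to the neighbouring methyl ester carbonyl, and collapse of the tetrahedral intermediate expels methoxide and forms C3–C4. The closest known reaction type is the base-mediated intramolecular Claisen (Dieckmann-type) condensation of O-acyl salicylate esters to 3-substituted 4-hydroxycoumarins. The pyranone of unit 1 closes in a 6-exo-trig mode at the ester carbonyl (6-(enolendo)-exo-trig in enolate terms), which is favoured. No stereocentre is formed, since C3 and C4 are both sp2 in the enolised β-keto lactone. The step needs C-acylation in preference to ketene-type fragmentation of the aryl ester, to acyl transfer to the liberated methoxide and to attack on the lactone or the C3'=C4' bond of unit 2. The fixed ortho relation of enolate and ester makes the six-membered intramolecular closure faster than any bimolecular path, the second equivalent of base converts the product into its stabilised lithium enolate so that the closure is irreversible, and addition of 10 to excess base at −78 °C keeps free methoxide away from unreacted aryl ester. Unit 2 has no acidic C–H and the hindered amide does not add to it, and the acidic quench would reclose any lactone that had opened.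

Step 8
Reactants: 11 7-(benzyloxy)-4-hydroxy-6-methoxy-3-[(6-methoxy-2-oxo-2H-chromen-7-yl)oxy]-2H-chromen-2-one
Product: 12 7-(benzyloxy)-6-methoxy-3-[(6-methoxy-2-oxo-2H-chromen-7-yl)oxy]-2-oxo-2H-chromen-4-yl trifluoromethanesulfonate
Conditions: Tf2O, Et3N, CH2Cl2, −20 to 0 °C
Reagents that add atoms: trifluoromethanesulfonic anhydride, O=S(=O)(OS(=O)(=O)C(F)(F)F)C(F)(F)F
Why: O-sulfonylation of the acidic 4-hydroxyl (a vinylogous carboxylic acid) gives the enol triflate, the usual activation of 4-hydroxycoumarins; no other hydroxyl is present.

Step 9
Reactants: 12 7-(benzyloxy)-6-methoxy-3-[(6-methoxy-2-oxo-2H-chromen-7-yl)oxy]-2-oxo-2H-chromen-4-yl trifluoromethanesulfonate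
Product: 13 7-(benzyloxy)-6-methoxy-3-[(6-methoxy-2-oxo-2H-chromen-7-yl)oxy]-2H-chromen-2-one
Conditions: Pd(OAc)2 (5 mol %), 1,1'-bis(diphenylphosphino)ferrocene (dppf, 10 mol %), HCO2H, Et3N, DMF, 60 °C
Reagents that add atoms: none
Why: Formate reduction of a vinyl triflate; zerovalent palladium, formed in the flask from divalent palladium in Pd(OAc)2 and the phosphine, inserts into the C4–O bond, triflate is exchanged for formate, and decarboxylation then reductive elimination give the C4–H bond. The benzyl ether, the methyl ethers and both lactones are inert to this homogeneous hydride source.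

Step 10
Reactants: 13 7-(benzyloxy)-6-methoxy-3-[(6-methoxy-2-oxo-2H-chromen-7-yl)oxy]-2H-chromen-2-one
Product: 14 7-hydroxy-6-methoxy-3-[(6-methoxy-2-oxo-2H-chromen-7-yl)oxy]-2H-chromen-2-one
Conditions: BCl3, pentamethylbenzene, CH2Cl2, −78 °C; then MeOH, aqueous work-up
Reagents that add atoms: none
Why: Lewis-acid cleavage of an aryl benzyl ether; BCl3 binds O7 and the benzyl cation is captured by pentamethylbenzene, which prevents benzylation of the rings. At −78 °C the aryl methyl ethers, the C3–O–C7' ether and both lactones should be retained.

## Compound list

1 | 2,4-dihydroxy-5-methoxybenzaldehyde | COc1cc(C=O)c(O)cc1O | starting material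
2 | 4-(benzyloxy)-2-hydroxy-5-methoxybenzaldehyde | COc1cc(C=O)c(O)cc1OCc1ccccc1 | intermediate
3 | 4-(benzyloxy)-2-hydroxy-5-methoxybenzoic acid | COc1cc(C(=O)O)c(O)cc1OCc1ccccc1 | intermediate
4 | methyl 4-(benzyloxy)-2-hydroxy-5-methoxybenzoate | COC(=O)c1cc(OC)c(OCc2ccccc2)cc1O | intermediate
5 | scopoletin (7-hydroxy-6-methoxy-2H-chromen-2-one) | COc1cc2ccc(=O)oc2cc1O | starting material
6 | tert-butyl bromoacetate | CC(C)(C)OC(=O)CBr | starting material
7 | tert-butyl [(6-methoxy-2-oxo-2H-chromen-7-yl)oxy]acetate | COc1cc2ccc(=O)oc2cc1OCC(=O)OC(C)(C)C | intermediate
8 | [(6-methoxy-2-oxo-2H-chromen-7-yl)oxy]acetic acid | COc1cc2ccc(=O)oc2cc1OCC(=O)O | intermediate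
9 | [(6-methoxy-2-oxo-2H-chromen-7-yl)oxy]acetyl chloride (not isolated) | COc1cc2ccc(=O)oc2cc1OCC(=O)Cl | intermediate
10 | methyl 4-(benzyloxy)-5-methoxy-2-({[(6-methoxy-2-oxo-2H-chromen-7-yl)oxy]acetyl}oxy)benzoate | COC(=O)c1cc(OC)c(OCc2ccccc2)cc1OC(=O)COc1cc2oc(=O)ccc2cc1OC | intermediate
11 | 7-(benzyloxy)-4-hydroxy-6-methoxy-3-[(6-methoxy-2-oxo-2H-chromen-7-yl)oxy]-2H-chromen-2-one | COc1cc2c(O)c(Oc3cc4oc(=O)ccc4cc3OC)c(=O)oc2cc1OCc1ccccc1 | intermediate
12 | 7-(benzyloxy)-6-methoxy-3-[(6-methoxy-2-oxo-2H-chromen-7-yl)oxy]-2-oxo-2H-chromen-4-yl trifluoromethanesulfonate | COc1cc2c(OS(=O)(=O)C(F)(F)F)c(Oc3cc4oc(=O)ccc4cc3OC)c(=O)oc2cc1OCc1ccccc1 | intermediate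
13 | 7-(benzyloxy)-6-methoxy-3-[(6-methoxy-2-oxo-2H-chromen-7-yl)oxy]-2H-chromen-2-one | COc1cc2cc(Oc3cc4oc(=O)ccc4cc3OC)c(=O)oc2cc1OCc1ccccc1 | intermediate
14 | 7-hydroxy-6-methoxy-3-[(6-methoxy-2-oxo-2H-chromen-7-yl)oxy]-2H-chromen-2-one | COc1cc2cc(Oc3cc4oc(=O)ccc4cc3OC)c(=O)oc2cc1O | target

## Step count and risks

Total step count: 10.
Longest linear sequence: 8 steps (steps 1, 2, 3, 6, 7, 8, 9, 10 from 1). The scopoletin branch (steps 4 and 5) joins at step 6 and is 7 steps long to the target.

Least certain steps:

**Step 7 (key step).**
- What may go wrong: fragmentation of the aryl ester enolate into an aryloxyketene and the salicylate phenoxide, or acyl transfer to the liberated methoxide. Both cleave the O-acyl bond instead of forming C3–C4. The cause is that the aryl ester is at once the enolate precursor and a good leaving group.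
- Fallback: form the same C3–C4 bond at the aldehyde oxidation level. It sets out from aldehyde 2 and acid chloride 9 (made from 8 as in step 6) and returns at 13. Acylation of 2 with 9 (Et3N, DMAP cat., CH2Cl2, 0 °C) should give 5-(benzyloxy)-2-formyl-4-methoxyphenyl [(6-methoxy-2-oxo-2H-chromen-7-yl)oxy]acetate F1. DBU in MeCN at rt to 50 °C should then effect the intramolecular aldol (Perkin-type) condensation with loss of water and deliver 13 directly. Steps 2, 3, 7, 8 and 9 would then be unnecessary.

**Step 9.**
- What may go wrong: loss of the triflyl group through attack of formate or amine at sulfur, or addition–elimination at C4, before oxidative addition takes place. The 4-triflate is a vinylogous mixed anhydride, and this would lead back to the enol or to 4-substituted products.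
- Fallback: replace the palladium-catalysed reduction by the classical chloride/dissolving-metal sequence. It sets out from 11 and returns at 13. POCl3 with Et3N in MeCN at reflux should convert 11 into 7-(benzyloxy)-4-chloro-6-methoxy-3-[(6-methoxy-2-oxo-2H-chromen-7-yl)oxy]-2H-chromen-2-one F2. Zn dust in AcOH/EtOH at rt to 50 °C should then remove the chlorine by electron transfer and protonation to give 13.

**Step 2.**
- What may go wrong: electrophilic chlorination or oxidation of the very electron-rich alkoxyphenol ring by the hypochlorous acid and chlorine dioxide formed during the chlorite oxidation, in competition with oxidation of the formyl group.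
- Fallback: mask the phenol before the oxidation and merge its release with the esterification. It sets out from 2 and returns at 4, bypassing 3. Ac2O and pyridine should give 5-(benzyloxy)-2-formyl-4-methoxyphenyl acetate F3. The same NaClO2 oxidation should then give 2-(acetyloxy)-4-(benzyloxy)-5-methoxybenzoic acid F4. Methanol with catalytic H2SO4 at reflux should remove the acetyl group by transesterification and form the methyl ester in one operation, giving 4.

**Step 10.**
- What may go wrong: concurrent cleavage of the 6-methoxy group next to the boron-bound O7, or Friedel–Crafts benzylation of the electron-rich rings if ionisation outruns capture of the benzyl cation.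
- Fallback: abandon acid-mediated cleavage and remove the benzyl group reductively. It sets out from 13 and returns at 14. Hydrogenolysis with H2 (1 atm) over palladium on carbon (Pd/C) in EtOAc/THF at rt, stopped after one equivalent of hydrogen, should give 14. No Lewis acid or carbocation is involved, and the conjugated C3'=C4' bond should be reduced much more slowly than the benzyl ether is cleaved. No new compound is involved.

## Further compounds

F1 | step 7 | 5-(benzyloxy)-2-formyl-4-methoxyphenyl [(6-methoxy-2-oxo-2H-chromen-7-yl)oxy]acetate | O=Cc1cc(OC)c(OCc2ccccc2)cc1OC(=O)COc1cc2oc(=O)ccc2cc1OC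
F2 | step 9 | 7-(benzyloxy)-4-chloro-6-methoxy-3-[(6-methoxy-2-oxo-2H-chromen-7-yl)oxy]-2H-chromen-2-one | COc1cc2c(Cl)c(Oc3cc4oc(=O)ccc4cc3OC)c(=O)oc2cc1OCc1ccccc1
F3 | step 2 | 5-(benzyloxy)-2-formyl-4-methoxyphenyl acetate | CC(=O)Oc1cc(OCc2ccccc2)c(OC)cc1C=O
F4 | step 2 | 2-(acetyloxy)-4-(benzyloxy)-5-methoxybenzoic acid | CC(=O)Oc1cc(OCc2ccccc2)c(OC)cc1C(=O)O
F0 | step 10 | none | none
A1 | alternative 1 | methyl (E)-3-(4-tert-butoxy-2-hydroxy-5-methoxyphenyl)-2-[(6-methoxy-2-oxo-2H-chromen-7-yl)oxy]prop-2-enoate | COC(=O)/C(Oc1cc2oc(=O)ccc2cc1OC)=C\c1cc(OC)c(OC(C)(C)C)cc1O
A2 | alternative 1 | pentacarbonyl[(1-tert-butoxyethenyl)(methoxy)methylidene]chromium, (CO)5Cr=C(OMe)C(OtBu)=CH2 | COC(C(=C)OC(C)(C)C)=[Cr](=C=O)(=C=O)(=C=O)(=C=O)=C=O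
A3 | alternative 1 | methyl (2E)-2-[(6-methoxy-2-oxo-2H-chromen-7-yl)oxy]pent-2-en-4-ynoate | COC(=O)/C(Oc1cc2oc(=O)ccc2cc1OC)=C\C#C
A4 | alternative 2 | 7-(benzyloxy)-6-methoxy-3-[(6-methoxy-2-oxo-3,4-dihydro-2H-chromen-7-yl)oxy]-2H-chromen-2-one | COc1cc2cc(Oc3cc4OC(=O)CCc4cc3OC)c(=O)oc2cc1OCc1ccccc1
A5 | alternative 2 | 6-{[7-(benzyloxy)-6-methoxy-2-oxo-2H-chromen-3-yl]oxy}-5-methoxy-2,3-dihydro-1H-inden-1-one | COc1cc2cc(Oc3cc4C(=O)CCc4cc3OC)c(=O)oc2cc1OCc1ccccc1
A6 | alternative 2 | 6-hydroxy-5-methoxy-2,3-dihydro-1H-inden-1-one | COc1cc2CCC(=O)c2cc1O
A7 | alternative 3 | 7-(benzyloxy)-6-methoxy-3-[(6-methoxy-2-oxo-2H-chromen-7-yl)oxy]-2H-chromen-2-one | COc1cc2cc(Oc3cc4oc(=O)ccc4cc3OC)c(=O)oc2cc1OCc1ccccc1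
A8 | alternative 3 | 3-(benzyloxy)-4-methoxyphenyl 3-methoxy-2-[(6-methoxy-2-oxo-2H-chromen-7-yl)oxy]prop-2-enoate (either alkene geometry) | COC=C(Oc1cc2oc(=O)ccc2cc1OC)C(=O)Oc1ccc(OC)c(OCc2ccccc2)c1
A9 | alternative 3 | 3-(benzyloxy)-4-methoxyphenol | COc1ccc(O)cc1OCc1ccccc1
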